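The phenol ring of the naphthalene (C1', C2', C3', C4', C4a', C8a') holds tetralin carbon C4 on C1' and oxygen on C4', para to each other. This is the C2/C5 pattern of a 2-substituted furan, so the ring is cut at C1'–C8a' and C4'–C4a' into 3-methoxybenzyne and a 2-(tetralin-4-yl)furan, and then at C4–C1' (cross-coupling).
A plain 2-alkylfuran would present its free C5 to the aryne carbon remote from OMe, which is the wrong sense. Its adduct could also ionise at C4', assisted by the ortho-methoxy ring, and suffer an alkyl shift.
The furan is therefore used one oxidation level higher, as its 5-triisopropylsilyloxy derivative. The tetralinyl-bearing carbon then becomes the nucleophilic terminus, and cleavage of the C4'–O bridge bond becomes the productive opening.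
Forward order: bought tetralone bicycle, C1 carbinol, C4 ketone, furan joined at C4 (Negishi), furan raised to the silyloxyfuran, phenol ring closed onto the aryne ring (step 9), bridged ketal collapsed to a p-quinol, zinc reduction back to the naphthol level.
Stereochemistry: C1 (S) comes from Noyori asymmetric transfer hydrogenation. C4 comes from syn-hydrogenation anti to the C1 silyl ether, which gives the cis relationship. The bridgehead and quinol centres are transient and are erased.

Key step: step 9

Remark: the SMILES encodes the cis-(1S,4S) isomer. Target numbering (tetralin C1–C8a, naphthalene primed) is used for all intermediates. The C4 descriptor reads R while C4 carries a carbon bonded to oxygen and S in the target, with no change in spatial arrangement.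

Step 1
Reactants: 1 5-methoxy-1-tetralone
Product: 2 (S)-5-methoxy-1,2,3,4-tetrahydronaphthalen-1-ol
Conditions: RuCl[(S,S)-TsDPEN](p-cymene) (0.5 mol %), HCO2H–Et3N (5:2), 30 °C
Reagents that add atoms: none
Why: Noyori asymmetric transfer hydrogenation, in which the (S,S)-configured ruthenium hydride/amine pair delivers hydride and proton to the Re face of aryl alkyl ketones through a CH–π-organised six-membered transition state; 1-tetralones are among the best substrates, so C1 should be set as S.

Step 2
Reactants: 2 (S)-5-methoxy-1,2,3,4-tetrahydronaphthalen-1-ol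
Product: 3 (S)-tert-butyl[(5-methoxy-1,2,3,4-tetrahydronaphthalen-1-yl)oxy]dimethylsilane
Conditions: TBSCl, imidazole, DMF, rt
Reagents that add atoms: tert-butyldimethylsilyl chloride, CC(C)(C)[Si](C)(C)Cl
Why: Imidazole-promoted silylation of a secondary alcohol, giving a bulky ether that protects the carbinol, shields C1–H in step 3 and acts as the steric control element in step 6.

Step 3
Reactants: 3 (S)-tert-butyl[(5-methoxy-1,2,3,4-tetrahydronaphthalen-1-yl)oxy]dimethylsilane
Product: 4 (S)-4-(tert-butyldimethylsilyloxy)-8-methoxy-3,4-dihydronaphthalen-1(2H)-one (ketone at C4 of the target numbering)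
Conditions: dirhodium tetracaprolactamate Rh2(cap)4 (1 mol %), t-BuOOH (5 equiv), NaHCO3, ClCH2CH2Cl, 40 °C
Reagents that add atoms: tert-butyl hydroperoxide, CC(C)(C)OO
Why: Catalytic benzylic C–H oxidation by tert-butylperoxyl radicals, where the electrophilic radical should prefer the open C4 methylene activated by the ortho methoxy group over the tertiary C1–H, which sits under the silyl ether and is attached meta to OMe, as is known for 5-methoxytetralins carrying a protected oxygen function at C1.

Step 4
Reactants: 4 (S)-4-(tert-butyldimethylsilyloxy)-8-methoxy-3,4-dihydronaphthalen-1(2H)-one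
Product: 5 (S)-4-(tert-butyldimethylsilyloxy)-8-methoxy-3,4-dihydronaphthalen-1-yl trifluoromethanesulfonate
Conditions: KN(SiMe3)2, THF, −78 °C; PhNTf2, −78 → 0 °C
Reagents that add atoms: N-phenylbis(trifluoromethanesulfonimide), O=S(=O)(N(c1ccccc1)S(=O)(=O)C(F)(F)F)C(F)(F)F
Why: Standard enol triflate formation by kinetic enolisation and O-sulfonylation; only C3 carries α-hydrogens, and the silyloxy group lies on the γ-carbon, so the enolate cannot expel it.

Step 5
Reactants: 5 (S)-4-(tert-butyldimethylsilyloxy)-8-methoxy-3,4-dihydronaphthalen-1-yl trifluoromethanesulfonate; 6 2-(trimethylsilyl)furan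
Product: 9 tert-butyl({(1S)-5-methoxy-4-[5-(trimethylsilyl)furan-2-yl]-1,2-dihydronaphthalen-1-yl}oxy)dimethylsilane, via 5-lithio-2-(trimethylsilyl)furan 7 (not isolated), via [5-(trimethylsilyl)furan-2-yl]zinc chloride 8 (not isolated)
Conditions: 6, n-BuLi, THF, −78 → 0 °C; ZnCl2, 0 °C → rt; 5, Pd(PPh3)4 (5 mol %), THF, 50 °C
Reagents that add atoms: none
Why: Negishi coupling, in which the only free α-position of the silylfuran is lithiated and passed to zinc and zerovalent palladium inserts into the vinyl C–OTf bond; the small furylzinc partner tolerates the peri methoxy group, and the strong base never meets a compound with a C4 stereocentre.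

Step 6
Reactants: 9 tert-butyl({(1S)-5-methoxy-4-[5-(trimethylsilyl)furan-2-yl]-1,2-dihydronaphthalen-1-yl}oxy)dimethylsilane
Product: 10 tert-butyl({(1S,4R)-5-methoxy-4-[5-(trimethylsilyl)furan-2-yl]-1,2,3,4-tetrahydronaphthalen-1-yl}oxy)dimethylsilane (cis)
Conditions: H2 (1 atm), palladium on carbon (5 % Pd/C), EtOAc, rt
Reagents that add atoms: none
Why: Heterogeneous syn-hydrogenation under substrate control, where peri strain with C8–H holds the C1 silyloxy group pseudoaxial so that it covers one alkene face, both hydrogens should arrive anti to it and the furyl group ends cis to OTBS (C4 = R), while the 2,5-disubstituted furan reduces far more slowly than the styrenyl alkene.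

Step 7
Reactants: 10 tert-butyl({(1S,4R)-5-methoxy-4-[5-(trimethylsilyl)furan-2-yl]-1,2,3,4-tetrahydronaphthalen-1-yl}oxy)dimethylsilane
Product: 11 5-[(1R,4S)-4-(tert-butyldimethylsilyloxy)-8-methoxy-1,2,3,4-tetrahydronaphthalen-1-yl]furan-2(3H)-one (β,γ-unsaturated butenolide)
Conditions: AcOOH (35 % in AcOH), NaOAc, CH2Cl2, 0 °C → rt
Reagents that add atoms: peracetic acid, CC(=O)OO
Why: Peracid oxidation of a 2-silylfuran to a butenolide (ipso attack at the silicon-bearing carbon, carbon-to-oxygen silyl shift, protodesilylation), run under buffered non-basic conditions that leave the aryl- and furyl-activated C4–H untouched.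

Step 8
Reactants: 11 5-[(1R,4S)-4-(tert-butyldimethylsilyloxy)-8-methoxy-1,2,3,4-tetrahydronaphthalen-1-yl]furan-2(3H)-one
Product: 12 tert-butyl({(1S,4R)-5-methoxy-4-[5-(triisopropylsilyloxy)furan-2-yl]-1,2,3,4-tetrahydronaphthalen-1-yl}oxy)dimethylsilane (cis)
Conditions: TIPSOTf, Et3N, CH2Cl2, 0 °C
Reagents that add atoms: triisopropylsilyl trifluoromethanesulfonate, CC(C)[Si](OS(=O)(=O)C(F)(F)F)(C(C)C)C(C)C
Why: Soft enolisation and O-silylation of a butenolide to a 2-silyloxyfuran, the standard preparation of these dienes; only the lactone α-hydrogens are acidic enough for Et3N, so C4 keeps its configuration.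

Step 9
Reactants: 12 tert-butyl({(1S,4R)-5-methoxy-4-[5-(triisopropylsilyloxy)furan-2-yl]-1,2,3,4-tetrahydronaphthalen-1-yl}oxy)dimethylsilane; 13 3-methoxy-2-(trimethylsilyl)phenyl trifluoromethanesulfonate
Product: 15 tert-butyl({(1S,4R)-5-methoxy-4-[5-methoxy-4-(triisopropylsilyloxy)-1,4-epoxy-1,4-dihydronaphthalen-1-yl]-1,2,3,4-tetrahydronaphthalen-1-yl}oxy)dimethylsilane (both bridgehead diastereomers), via 3-methoxybenzyne 14 (not isolated)
Conditions: 13 (1.5 equiv), CsF (3 equiv), MeCN–toluene (1:1), rt
Reagents that add atoms: none
Why: Fluoride attacks the unhindered aryl SiMe3 of 13 and 1,2-elimination of triflate releases aryne 14, which adds across C2 and C5 of the silyloxyfuran in a concerted but asynchronous [4+2] cycloaddition, the known aryne–furan Diels–Alder reaction, for which 2-alkoxy- and 2-silyloxyfurans are established partners of 3-alkoxybenzynes. The six-membered carbocycle C1'–C2'–C3'–C4'–C4a'–C8a' closes by intermolecular cycloaddition, with the σ-bonds C1'–C8a' and C4'–C4a' forming on one furan face while the furan oxygen becomes a one-atom bridge. The selectivity needed is regiochemical: the inductively distorted aryne is most electrophilic at the carbon remote from OMe, and the silyloxy group makes the tetralinyl-bearing furan carbon (the terminus of a vinylogous silyl ketene acetal) the most nucleophilic site, so C1'–C8a' should lead and the ketal carbon C4' should end next to C5'–OMe, a sense that the bulk of the tetralinyl group reinforces. The two new bridgehead centres depend only on which furan face is attacked; they are not controlled and need not be, since C4' is planarised in step 10 and C1' in step 11. Chemoselectivity rests on the large size difference between SiMe3 and Si(i-Pr)3 towards sparingly soluble CsF, and the neutral medium should spare the benzylic OTBS group and C4–H.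

Step 10
Reactants: 15 tert-butyl({(1S,4R)-5-methoxy-4-[5-methoxy-4-(triisopropylsilyloxy)-1,4-epoxy-1,4-dihydronaphthalen-1-yl]-1,2,3,4-tetrahydronaphthalen-1-yl}oxy)dimethylsilane
Product: 16 4-hydroxy-4-[(1R,4S)-4-hydroxy-8-methoxy-1,2,3,4-tetrahydronaphthalen-1-yl]-8-methoxynaphthalen-1(4H)-one (p-quinol, both C1' epimers)
Conditions: TBAF, AcOH (1:1, 4 equiv), THF, 0 °C → rt
Reagents that add atoms: none
Why: Fluoride desilylation, in which loss of the silyl group from the bridgehead ketal oxygen unmasks a hemiketal that collapses by breaking the C4'–O bridge bond to give the C4' ketone and the C1' carbinol, while the same reagent frees the C1 alcohol and any adduct already desilylated in step 9 converges on the same product.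

Step 11
Reactants: 16 4-hydroxy-4-[(1R,4S)-4-hydroxy-8-methoxy-1,2,3,4-tetrahydronaphthalen-1-yl]-8-methoxynaphthalen-1(4H)-one
Product: 17 (1S,4S)-4-(4-hydroxy-5-methoxynaphthalen-1-yl)-5-methoxy-1,2,3,4-tetrahydronaphthalen-1-ol
Conditions: Zn dust, AcOH–THF (1:1), rt
Reagents that add atoms: none
Why: Reductive aromatisation of a p-quinol, in which two-electron reduction of the dienone and vinylogous β-elimination of the C1' hydroxyl as water restore the naphthalene with oxygen left on C4'; no cation forms next to C4–H, so both stereocentres should persist, and the air-sensitive naphthol is released under reducing acidic conditions.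

Compound list
1 | 5-methoxy-1-tetralone | COc1cccc2c1CCCC2=O | starting material
2 | (S)-5-methoxy-1,2,3,4-tetrahydronaphthalen-1-ol | COc1cccc2c1CCC[C@@H]2O | intermediate
3 | (S)-tert-butyl[(5-methoxy-1,2,3,4-tetrahydronaphthalen-1-yl)oxy]dimethylsilane | COc1cccc2c1CCC[C@@H]2O[Si](C)(C)C(C)(C)C | intermediate
4 | (S)-4-(tert-butyldimethylsilyloxy)-8-methoxy-3,4-dihydronaphthalen-1(2H)-one | COc1cccc2c1C(=O)CC[C@@H]2O[Si](C)(C)C(C)(C)C | intermediate
5 | (S)-4-(tert-butyldimethylsilyloxy)-8-methoxy-3,4-dihydronaphthalen-1-yl trifluoromethanesulfonate | COc1cccc2c1C(OS(=O)(=O)C(F)(F)F)=CC[C@@H]2O[Si](C)(C)C(C)(C)C | intermediate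
6 | 2-(trimethylsilyl)furan | C[Si](C)(C)c1ccco1 | starting material
7 | 5-lithio-2-(trimethylsilyl)furan | C[Si](C)(C)c1ccc([Li])o1 | intermediate (not isolated)
8 | [5-(trimethylsilyl)furan-2-yl]zinc chloride | C[Si](C)(C)c1ccc([Zn]Cl)o1 | intermediate (not isolated)
9 | tert-butyl({(1S)-5-methoxy-4-[5-(trimethylsilyl)furan-2-yl]-1,2-dihydronaphthalen-1-yl}oxy)dimethylsilane | COc1cccc2c1C(c1ccc([Si](C)(C)C)o1)=CC[C@@H]2O[Si](C)(C)C(C)(C)C | intermediate
10 | tert-butyl({(1S,4R)-5-methoxy-4-[5-(trimethylsilyl)furan-2-yl]-1,2,3,4-tetrahydronaphthalen-1-yl}oxy)dimethylsilane (cis) | COc1cccc2c1[C@H](c1ccc([Si](C)(C)C)o1)CC[C@@H]2O[Si](C)(C)C(C)(C)C | intermediate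
11 | 5-[(1R,4S)-4-(tert-butyldimethylsilyloxy)-8-methoxy-1,2,3,4-tetrahydronaphthalen-1-yl]furan-2(3H)-one | COc1cccc2c1[C@H](C1=CCC(=O)O1)CC[C@@H]2O[Si](C)(C)C(C)(C)C | intermediate
12 | tert-butyl({(1S,4R)-5-methoxy-4-[5-(triisopropylsilyloxy)furan-2-yl]-1,2,3,4-tetrahydronaphthalen-1-yl}oxy)dimethylsilane (cis) | COc1cccc2c1[C@H](c1ccc(O[Si](C(C)C)(C(C)C)C(C)C)o1)CC[C@@H]2O[Si](C)(C)C(C)(C)C | intermediate
13 | 3-methoxy-2-(trimethylsilyl)phenyl trifluoromethanesulfonate | COc1cccc(OS(=O)(=O)C(F)(F)F)c1[Si](C)(C)C | starting material
14 | 3-methoxybenzyne | COC1=CC=CC#C1 | intermediate (not isolated)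
15 | tert-butyl({(1S,4R)-5-methoxy-4-[5-methoxy-4-(triisopropylsilyloxy)-1,4-epoxy-1,4-dihydronaphthalen-1-yl]-1,2,3,4-tetrahydronaphthalen-1-yl}oxy)dimethylsilane (bridgeheads unassigned) | COc1cccc2c1[C@H](C45C=CC(O[Si](C(C)C)(C(C)C)C(C)C)(O4)c4c(OC)cccc54)CC[C@@H]2O[Si](C)(C)C(C)(C)C | intermediate
16 | 4-hydroxy-4-[(1R,4S)-4-hydroxy-8-methoxy-1,2,3,4-tetrahydronaphthalen-1-yl]-8-methoxynaphthalen-1(4H)-one (C1' unassigned) | COc1cccc2c1[C@H](C1(O)C=CC(=O)c3c(OC)cccc31)CC[C@@H]2O | intermediate
17 | (1S,4S)-4-(4-hydroxy-5-methoxynaphthalen-1-yl)-5-methoxy-1,2,3,4-tetrahydronaphthalen-1-ol | COc1cccc2c1[C@H](c1ccc(O)c3c(OC)cccc13)CC[C@@H]2O | target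

Total step count: 11
Longest linear sequence: 11 steps (1 → 17). Compounds 6 and 13 are bought and enter at steps 5 and 9.

Steps most likely to fail

Step 9. Fluoride may strip the silyl group from the ketene-acetal oxygen of 12 before the aryne is trapped. The alkoxide released by early ketal cleavage may also consume the aryne. The fallback runs from 12 back to 15 and makes the aryne without any silaphile. Commercial 2-bromo-3-methoxyphenol is triflated (Tf2O, pyridine, CH2Cl2, 0 °C) to 2-bromo-3-methoxyphenyl trifluoromethanesulfonate F1. Slow addition of n-BuLi to a mixture of F1 and 12 in THF at −78 °C triggers bromine–lithium exchange and loss of lithium triflate. This gives the same aryne 14, which 12 should trap to 15. Halogen–metal exchange of this kind is the established way to generate 3-alkoxybenzynes in the presence of silyl ketene acetals.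

Step 3. Hydrogen abstraction may occur at the α-silyloxy C1–H, with loss of the protecting group and of the stereocentre, or the oxidation may stall at partial conversion. The fallback runs from 2 back to 4 and deactivates C1–H electronically instead of sterically.
- Compound 2 is acetylated (Ac2O, pyridine, DMAP, CH2Cl2) to (S)-5-methoxy-1,2,3,4-tetrahydronaphthalen-1-yl acetate F2.
- F2 is oxidised with CrO3 in aqueous AcOH at 0–10 °C, the classical conversion of 1-acetoxytetralins into 4-acetoxy-1-tetralones, to (1S)-5-methoxy-4-oxo-1,2,3,4-tetrahydronaphthalen-1-yl acetate F3.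
- F3 is methanolysed (K2CO3, MeOH, 0 °C) to (S)-4-hydroxy-8-methoxy-3,4-dihydronaphthalen-1(2H)-one F4.
- F4 is silylated (TBSCl, imidazole, DMF) to 4.

Step 6. The two alkene faces may be poorly discriminated, or the furan ring may slowly saturate and the benzylic C–O bond may undergo hydrogenolysis on the metal surface. The fallback runs from 9 back to 10 and hands the facial choice from the substrate to a chiral homogeneous catalyst. This is asymmetric hydrogenation with the cationic iridium phosphinooxazoline complex [Ir(cod)(tBu-PHOX)][B(C6H3(CF3)2)4] (H2 50 bar, CH2Cl2, rt). That catalyst class is designed for unfunctionalised trisubstituted aryl alkenes such as 1-aryl-3,4-dihydronaphthalenes. The ligand antipode that reinforces delivery anti to OTBS is used. No new compound is made (F0).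

Further compounds
F1 | step 9 | 2-bromo-3-methoxyphenyl trifluoromethanesulfonate | COc1cccc(OS(=O)(=O)C(F)(F)F)c1Br
F2 | step 3 | (S)-5-methoxy-1,2,3,4-tetrahydronaphthalen-1-yl acetate | COc1cccc2c1CCC[C@@H]2OC(C)=O
F3 | step 3 | (1S)-5-methoxy-4-oxo-1,2,3,4-tetrahydronaphthalen-1-yl acetate | COc1cccc2c1C(=O)CC[C@@H]2OC(C)=O
F4 | step 3 | (S)-4-hydroxy-8-methoxy-3,4-dihydronaphthalen-1(2H)-one | COc1cccc2c1C(=O)CC[C@@H]2O
F0 | step 6 | none | none
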